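The constants used here are assumed; the flask was simulated.

A small charge of substrate has little company, so ring closing, which needs no partner, should take most of it. This flask is charged fuller, and what I want to know is how much that costs.

substrate 1.0 M; time 5.0 min

    substrate → single ring (k1 = 0.19 s⁻¹)
    2 substrate → open dimer (k2 = 0.076 L mol⁻¹ s⁻¹)
    open dimer → ring dimer (k3 = 0.035 s⁻¹)
    substrate + open dimer → open trimer (k4 = 0.065 L mol⁻¹ s⁻¹)
    substrate + single ring → side product (k5 = 0.18 L mol⁻¹ s⁻¹)

- which holds at 5.0 min: what has brought the reaction to rest, or that it has not come to rest (forward and back rates have come level / all of the substrate has reacted / it is still moving)
- single ring at 5.0 min, in percent of the substrate charged
- side product at 5.0 min, in percent of the substrate charged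
- amount of single ring if the flask were left three thousand times as long, in percent of the substrate charged

- a species is counted by the substrate in it: one open dimer or ring dimer or side product counts as two
- a species is counted by the substrate in it: one open trimer counts as three
- two of one species on the left: rate k times its square, two consumed each time
- the reaction counts as stopped when no species that holds the substrate changes by six tenths of a point or more over the second half of the time
- run time (flask): 5.0 min

I run the flask in slow motion, in fractions of the charge. In the first instants substrate stands at the whole charge, and closing takes it at 0.19 s⁻¹, faster than pairing into open dimer at 0.152 s⁻¹. Per single ring made, pairing's loss scales with the substrate fraction, which at small charge averages 0.5 as it falls from whole to zero.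

In the middle, single ring has built up and capture into side product matters: the ring's half-life by capture, at substrate as charged, is 0.064 min, close to the substrate's 0.061 min by closing. Each capture costs one ring and one substrate, and the ring fraction also averages 0.5. Adding the losses gives my quantity, the balance charge: the closing constant over the sum of the pairing and capture constants.

share lost at small charge = charge / balance charge
balance charge = 0.19 s⁻¹ / (0.076 L mol⁻¹ s⁻¹ + 0.18 L mol⁻¹ s⁻¹) = 0.742 M

This flask holds more than that, so the line overshoots. At large charge, on my reckoning, capture undoes closing once the ring reaches a level where substrate cancels, the closing constant over the capture constant, 1.06 M, so the ring's fraction falls as that level over the charge. I join the ends with the simplest form that keeps the small-charge slope, with the balance charge as its crossover concentration; its large-charge level is lower than that ring level, so the form matches the small-charge end and lies low at the large one: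

single ring share = balance charge / (balance charge + charge) = 42.6 %

At the end, the run spans 82.0 substrate half-lives by closing, far longer than one such half-life. On my reckoning the substrate has reacted through long before the reading, capture has stopped, and open dimer closes to ring dimer with half-life 0.33 min, away from single ring. A later reading shows the same single ring.

The forecast says all of the substrate has reacted, with 44.5 % single ring, 27.5 % side product and 44.5 % after the long wait, since “single ring and side product are already frozen”. Its single ring stands above mine.

The flask gives all of the substrate has reacted, with 46.2 % single ring, 29.1 % side product and 46.2 % after the long wait. From 2.50 min to 5.0 min no share moves by more than 0.11 percentage points, so the reading in this flask depends on its charge and not on the hour. My joined line falls 3.6 points short, and read backwards the flask's single ring corresponds to a balance charge of 0.857 M.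

For the neighbour flask charged with 0.25 M, the balance charge gives 74.8 % single ring. The computed neighbour holds 75.9 %.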